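(All constants were set for the occasion.)

Compare ochre, teal and green: they take the same charges of Q and E, but the feeding differs.

    2 Q → Q2 (k1 = 10 M⁻¹ h⁻¹)
    Q + E → Q.E, rate k2*[Q]^0.5*[E]^0.5 (k2 = 8.0 h⁻¹)
    Q.E ⇌ G (K3 = 1.0, k3 = 0.12 h⁻¹)
    Q ⇌ L (K4 = 32, k4 = 0.16 h⁻¹)

| setting | ochre | teal | green |
|---|---|---|---|
| Q | 0.20 M | 0.20 M | 0.20 M (fed, over 4.0 h) |
| E | 0.120 M (fed, over 4.0 h) | 0.120 M | 0.120 M |
| time | 5.0 h | 5.0 h | 5.0 h |
| remark | all else is in the flask from the start; the feed brings no volume worth counting | everything together at the start | all else is in the flask from the start; the feed brings no volume worth counting |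

* which flask leads in amount of G, in percent of the Q charged ("all alike" within 1.5 percentage points) (ochre / teal / green / all alike)
* how much G is there at the end, in percent of the Q charged: ochre
* how much G is there at the end, in percent of the Q charged: teal
* how much G is there at the end, in percent of the Q charged: green

Call the sum of Q.E and G the pot. The step Q.E ⇌ G has an equilibrium constant of 1.0, the symmetric case, so a batch of Q.E ends at 50.0% as G. Take that as the top of the scale. Forward and back together, the batch relaxes at λ = 0.240 h⁻¹, a half-life of 2.89 h. The fraction standing as G at age t is then that top times one minus exp(−λt). At age 5.0 h a batch holds 34.9% as G; call this fraction, at any age, the relaxed share.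

Now take the extremes. If all Q.E is born at the start, the share is 34.9%. If all is born at the last moment, the share is zero. A real flask lies between. The share curve bends over with age, so the average over a flask's batches stands at or under the share of their mean age.

In teal and green, take E as the limiting reagent and the pot as 60.0% of the Q charged. Teal sits at the first extreme, which gives G of 21.0%. Green receives Q at 0.0500 M h⁻¹, which matches E after 2.40 h. Its mean age is 3.80 h and the share at that age is 29.9%, so green's G stands at or under 17.9%. In ochre, Q has a first half-life of 0.250 h by dimerisation, shorter than the feed of 4.0 h. I cannot reckon ochre's pot by hand, so I only rank it last.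

The forecast gives 7.6% for ochre, 20.7% for teal and 17.4% for green, with teal leading: “the earlier the Q.E forms the more G appears by 5 h”. Its teal and green stand below mine, and it gives ochre a figure where I have none.

The flask gives 7.77% in ochre, 20.8% in teal and 17.7% in green, and teal leads. Teal holds 34.6% of its pot as G, beside the relaxed share of 34.9%. At 0.139 h, ochre's Q goes into Q2 10 times as fast as into Q.E, and ochre's pot ends at 24.8%. Ochre's median turnover of Q with E falls at 0.840 h, an age of 4.16 h and a share of 31.6%. The neighbour of ochre charged with 0.12 M of Q holds 11.9% G beside 25.6% Q.E, a share of 31.7%.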